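(The earlier runs and the new flask were computed with made-up constants; scatter was added.)

A ratio of 11.2 between the early rates of two flasks, alike in charge apart from the Prd seeded into one, opens the question below.

| setting | south-east | north | west |
|---|---|---|---|
| Sub | 150 mM | 150 mM | 60.0 mM |
| Rgt | 300 mM | 300 mM | 300 mM |
| Cat | 3.00 mM | 3.00 mM | 3.00 mM |
| Prd |  | 75.0 mM |  |
| time |  |  | 3.8 min |

| run | time / min | [Prd] / mM |
|---|---|---|
| south-east run | 0.14 | 1.3 |
| south-east run | 0.41 | 3.0 |
| south-east run | 0.79 | 11.0 |
| south-east run | 1.3 | 18.6 |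
| south-east run | 1.8 | 33.6 |
| south-east run | 2.4 | 52.9 |
| south-east run | 3.1 | 78.5 |
| south-east run | 3.8 | 99.2 |
| north run | 0.14 | 88.3 |
| north run | 0.41 | 110.4 |
| north run | 0.79 | 137.8 |
| north run | 1.3 | 169.2 |
| north run | 1.8 | 190.1 |
| north run | 2.4 | 205.2 |
| north run | 3.1 | 215.6 |
| north run | 3.8 | 218.8 |

(each reading ± 1 mM)

- Overall: Sub + Rgt -> Prd, with Cat as catalyst.
- Constant volume, constant temperature.
- Readings of a species count what is bound in complexes too.
- "The second partner" is Rgt.

* Prd in the west run at 3.8 min, as a share of the Sub charged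

The south-east flask makes Prd at 7.32 mM min⁻¹ up to its second reading, and this reading stands for b, the Prd-free rate. The north flask makes 81.9 mM min⁻¹ between its first two readings, at [Prd] 99.4 mM, [Sub] 126 mM and [Rgt] 276 mM. Taking off b leaves a Prd-driven rate of 74.5 mM min⁻¹. Taken as proportional to [Sub][Rgt][Prd], it gives the west charge a growth constant c of 0.390 min⁻¹.

The crossover [Prd], b/c, is the concentration at which the two rates are equal: 18.8 mM on the west charge. Below it the Prd-free rate is the larger of the two; above it the Prd-driven rate is.

With [Prd] starting from zero, growth follows (b/c)(exp(ct) − 1). Mid-run consumption is taken as b·t, 27.8 mM, which lowers c to 0.190 min⁻¹. This first reckoning puts the west flask at 67.9%.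

The weak link is b itself, held constant as Sub falls. Between 1.8 min and 2.4 min the north flask, at [Prd] 198 mM, [Sub] 27.3 mM and [Rgt] 177 mM, leaves a Prd-free reading of 4.40 mM min⁻¹, give or take 2.36 mM min⁻¹. That is more than the 0.789 mM min⁻¹ that proportion to [Sub][Rgt] gives. The mean of the two readings, 5.86 mM min⁻¹, serves for the west run, with mid-run consumption 22.3 mM, c 0.227 min⁻¹, and a committed 58.9%.

The forecast is lower, at 32%. It reads “a small background path equivalent to about 6 mM of Prd” and keeps that offset in the west flask, where the crossover reckoned here stands at 18.8 mM.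

The west flask gives 63.7%, or 38.2 mM of Prd, twice its crossover of 18.8 mM.

    Cat + Sub ⇌ Cat.Sub, settled at all times (3.650 M⁻¹)
    Cat.Sub + Rgt ⇌ Cat.Sub.Rgt, settled at all times (66.90 M⁻¹)
    Cat.Sub.Rgt → Prd + Cat (3.048 min⁻¹)
    Sub + Rgt + Prd → 2 Prd (23.04 M⁻² min⁻¹)

Reckoned with [Sub] and [Rgt] as charged in the west flask, Cat.Sub.Rgt, the resting state, holds about 78.3% of Cat at the start. On the south-east charge the crossover comes to 7.51 mM. At the second south-east reading, [Prd] 3.0 mM, this crossover gives the Prd-free rate a share of 71.5% of the total; the apparent order in [Cat] early in that run is 0.72.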